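The flavanone's ring C is closed last, by joining C3 to C2. Ring B and C2 travel through the synthesis as an ordinary 4-(benzyloxy)benzyl ether on the phenol oxygen that becomes O1, and the acetyl group is converted into a diazoketone. A chiral dirhodium carboxylate then inserts the carbenoid carbon (C3) into one of the two enantiotopic benzylic C–H bonds, forming the C2–C3 bond, the pyranone ring and the C2 stereocentre in one operation. The step exploits the hydridic C2–H flanked by O1 and the para-oxygenated ring B. The hindered biaryl bond to a preformed luteolin unit is made earlier by Suzuki coupling.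

Key step: step 10

Remarks on the chemistry (assumptions):
- The target SMILES corresponds to the (2R) flavanone, and the route is written for that enantiomer.
- The target carries no axial descriptor, so the biaryl axis (flavanone C6 to luteolin C6') is treated as freely rotating. Protected intermediates may show slowly interconverting rotamers, which converge on deprotection.
- The sense of induction of the dirhodium catalyst on this substrate cannot be predicted with confidence. The route is written with Rh2(S-PTTL)4; its mirror-image catalyst Rh2(R-PTTL)4 would be used instead if a trial on 15 favours the (S) product.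

Step 1
Reactants: 1 3,4-bis(benzyloxy)benzaldehyde
Product: 2 2-bromo-4,5-bis(benzyloxy)benzaldehyde
Conditions: Br2 (1.05 equiv), NaOAc, AcOH, rt
Reagents that add atoms: bromine, BrBr
Why: Electrophilic aromatic bromination should go para to the 3-benzyloxy group and ortho to the formyl group, as with veratraldehyde, while NaOAc buffers the HBr so that the benzyl ethers survive.

Step 2
Reactants: 2 2-bromo-4,5-bis(benzyloxy)benzaldehyde; 3 1-[2-hydroxy-4,6-bis(benzyloxy)phenyl]ethanone
Product: 4 (E)-1-[2-hydroxy-4,6-bis(benzyloxy)phenyl]-3-[2-bromo-4,5-bis(benzyloxy)phenyl]prop-2-en-1-one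
Conditions: KOH (50% aq), EtOH/THF, rt
Reagents that add atoms: none
Why: Claisen–Schmidt condensation of the methyl ketone enolate with the non-enolisable aldehyde, followed by E1cB dehydration, should give the E-chalcone with the chelated hydroxyl free for the later ring closure.

Step 3
Reactants: 4 the chalcone
Product: 6 5,7-bis(benzyloxy)-2-[2-bromo-4,5-bis(benzyloxy)phenyl]-4H-chromen-4-one, via racemic flavanone 5 (not isolated)
Conditions: I2 (10 mol%), DMSO, 130 °C
Reagents that add atoms: none
Why: Iodine-catalysed oxidative cyclisation of a 2'-hydroxychalcone in DMSO (oxa-Michael closure to the flavanone, then dehydrogenation with DMSO as terminal oxidant) should give the flavone without touching the aryl bromide or the benzyl ethers.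

Step 4
Reactants: 6 the 6'-bromoflavone
Product: 7 5,7-bis(benzyloxy)-2-[4,5-bis(benzyloxy)-2-(4,4,5,5-tetramethyl-1,3,2-dioxaborolan-2-yl)phenyl]-4H-chromen-4-one
Conditions: B2pin2, Pd(dppf)Cl2 (5 mol%), KOAc, 1,4-dioxane, 90 °C
Reagents that add atoms: bis(pinacolato)diboron, CC1(C)OB(B2OC(C)(C)C(C)(C)O2)OC1(C)C
Why: Miyaura borylation (zerovalent palladium formed in situ inserts into C–Br, then acetate-assisted transmetalation with the diboron) should give the pinacol boronate, the weak base KOAc preventing Suzuki homocoupling and leaving the chromone intact.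

Step 5
Reactants: 8 1-(2,4,6-trihydroxyphenyl)ethanone; 9 1-(benzyloxy)-4-(chloromethyl)benzene (2.1 equiv)
Product: 10 1-{2-hydroxy-4,6-bis[(4-(benzyloxy)benzyl)oxy]phenyl}ethanone
Conditions: K2CO3, DMF, rt to 50 °C
Reagents that add atoms: none
Why: Williamson etherification in which the 4-hydroxyl and one 2-hydroxyl are alkylated while the remaining ortho hydroxyl, hydrogen-bonded to the acetyl carbonyl, stays free, as is usual for phloroacetophenone with two equivalents of a benzyl halide.

Step 6
Reactants: 10 the bis-ether acetophenone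
Product: 11 1-{2-hydroxy-3-iodo-4,6-bis[(4-(benzyloxy)benzyl)oxy]phenyl}ethanone
Conditions: BnMe3N+ ICl2− (1.0 equiv), NaHCO3, CH2Cl2/MeOH, rt
Reagents that add atoms: benzyltrimethylammonium dichloroiodate, C[N+](C)(C)Cc1ccccc1.Cl[I-]Cl
Why: Electrophilic aromatic iodination should occur ortho to the free chelated hydroxyl (position 3), the usual preference of 2-hydroxy-4,6-dialkoxyacetophenones with this reagent, which places the halogen next to the oxygen that becomes the 5-hydroxyl and so fixes the 6-linkage.

Step 7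
Reactants: 11 the iodophenol
Product: 12 1-{3-iodo-4,6-bis[(4-(benzyloxy)benzyl)oxy]-2-[(4-(trifluoromethyl)benzyl)oxy]phenyl}ethanone
Conditions: 4-(trifluoromethyl)benzyl bromide, K2CO3, DMF, 60 °C
Reagents that add atoms: 4-(trifluoromethyl)benzyl bromide, FC(F)(F)c1ccc(CBr)cc1
Why: Williamson etherification of the chelated phenol; this group is chosen because its electron-poor benzylic C–H bonds should be inert to the electrophilic carbenoid of step 10 while the ether stays cleavable by hydrogenolysis.

Step 8
Reactants: 12 the aryl iodide; 7 the flavone boronate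
Product: 13 2-{2-[3-acetyl-4,6-bis({4-(benzyloxy)benzyl}oxy)-2-({4-(trifluoromethyl)benzyl}oxy)phenyl]-4,5-bis(benzyloxy)phenyl}-5,7-bis(benzyloxy)-4H-chromen-4-one
Conditions: Pd(OAc)2 (5 mol%), SPhos (10 mol%), K3PO4, toluene/H2O (10:1), 90 °C
Reagents that add atoms: none
Why: Suzuki–Miyaura coupling in which the bulky, electron-rich biarylphosphine SPhos promotes oxidative addition of zerovalent palladium to the di-ortho-substituted aryl iodide and reductive elimination of the tri-ortho-substituted biaryl.

Step 9
Reactants: 13 the biaryl methyl ketone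
Product: 15 2-{2-[3-(2-diazoacetyl)-4,6-bis({4-(benzyloxy)benzyl}oxy)-2-({4-(trifluoromethyl)benzyl}oxy)phenyl]-4,5-bis(benzyloxy)phenyl}-5,7-bis(benzyloxy)-4H-chromen-4-one, via trifluoroacetyl ketone 14 (not isolated)
Conditions: LiN(SiMe3)2, THF, −78 °C; CF3CO2CH2CF3; cold 1 M HCl work-up; then 4-acetamidobenzenesulfonyl azide, Et3N, H2O, MeCN, rt
Reagents that add atoms: 4-acetamidobenzenesulfonyl azide, CC(=O)Nc1ccc(S(=O)(=O)N=[N+]=[N-])cc1 (the diazo nitrogens of 15); 2,2,2-trifluoroethyl trifluoroacetate, O=C(OCC(F)(F)F)C(F)(F)F (the trifluoroacetyl group of 14 only)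
Why: Detrifluoroacetylative Regitz-type diazo transfer, in which Claisen trifluoroacetylation of the kinetic lithium enolate activates the methyl group and the sulfonyl azide then transfers N2 with loss of the trifluoroacetyl group as the N-acylsulfonamide, is reliable for aryl methyl ketones and should spare the flavone and all ethers.

Step 10
Reactants: 15 the diazoketone
Product: 16 2-{2-[(2R)-2-[4-(benzyloxy)phenyl]-7-({4-(benzyloxy)benzyl}oxy)-4-oxo-5-({4-(trifluoromethyl)benzyl}oxy)chroman-6-yl]-4,5-bis(benzyloxy)phenyl}-5,7-bis(benzyloxy)-4H-chromen-4-one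
Conditions: Rh2(S-PTTL)4 (dirhodium tetrakis[N-phthaloyl-(S)-tert-leucinate], 2 mol%), CH2Cl2, slow addition of 15, 0 °C to rt
Reagents that add atoms: none
Why: The dirhodium tetracarboxylate expels N2 from 15 to give an electrophilic rhodium carbenoid at C3, which inserts through a concerted, asynchronous, hydride-transfer-like three-centre transition state into a benzylic C–H bond of the O–CH2Ar group on the neighbouring phenol oxygen, so that C3–C2 forms as C–H breaks and the catalyst is released. The closest known reaction type is the dirhodium-carboxylate-catalysed intramolecular C–H insertion of ortho-alkoxyaryl diazoketones to chroman-4-ones. Ring C (C4a–C4–C3–C2–O1–C8a) closes by 1,6-insertion, the six-membered mode in which the positive charge building at C2 is stabilised by O1 and by the para-benzyloxyphenyl ring B. The C2 stereocentre arises by selection between the two enantiotopic benzylic hydrogens and is controlled by the chiral pocket of the four N-phthaloyl-tert-leucinate ligands, since no resident stereocentre competes. The step needs chemoselectivity for insertion over attack on an ether oxygen (oxonium ylide, then 1,2-benzyl shift to a benzofuran-3-one), which the weakly basic acyl-conjugated aryl ether oxygens, the doubly activated C–H bond and the bulky carboxylate catalyst in a non-coordinating solvent should favour. It also needs site selectivity between the two ortho ethers, which the 4-(trifluoromethyl)benzyl group on the other oxygen secures because its C–H bonds are deactivated towards the electrophilic carbenoid and shielded by the adjacent biaryl.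

Step 11
Reactants: 16 the protected (R)-flavanone–flavone
Product: 17 2-{2-[(2R)-5,7-dihydroxy-2-(4-hydroxyphenyl)-4-oxochroman-6-yl]-4,5-dihydroxyphenyl}-5,7-dihydroxy-4H-chromen-4-one (the target)
Conditions: H2 (1 atm), Pd/C (10 wt% palladium on carbon), THF/MeOH, rt
Reagents that add atoms: none
Why: Hydrogenolysis of the eight benzylic C–O bonds of the protecting groups under neutral conditions should release all seven phenols without epimerising C2, phenolic benzyl-type ethers being cleaved much faster than the ring C C2–O1 bond or the flavone C2=C3 bond is reduced.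

Compound list
1 | 3,4-bis(benzyloxy)benzaldehyde | O=Cc1ccc(OCc2ccccc2)c(OCc2ccccc2)c1 | starting material
2 | 2-bromo-4,5-bis(benzyloxy)benzaldehyde | O=Cc1cc(OCc2ccccc2)c(OCc2ccccc2)cc1Br | intermediate
3 | 1-[2-hydroxy-4,6-bis(benzyloxy)phenyl]ethanone | CC(=O)c1c(O)cc(OCc2ccccc2)cc1OCc1ccccc1 | starting material
4 | (E)-1-[2-hydroxy-4,6-bis(benzyloxy)phenyl]-3-[2-bromo-4,5-bis(benzyloxy)phenyl]prop-2-en-1-one | O=C(/C=C/c1cc(OCc2ccccc2)c(OCc2ccccc2)cc1Br)c1c(O)cc(OCc2ccccc2)cc1OCc1ccccc1 | intermediate
5 | racemic 5,7-bis(benzyloxy)-2-[2-bromo-4,5-bis(benzyloxy)phenyl]chroman-4-one | O=C1CC(c2cc(OCc3ccccc3)c(OCc3ccccc3)cc2Br)Oc2cc(OCc3ccccc3)cc(OCc3ccccc3)c21 | intermediate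
6 | 5,7-bis(benzyloxy)-2-[2-bromo-4,5-bis(benzyloxy)phenyl]-4H-chromen-4-one | O=c1cc(-c2cc(OCc3ccccc3)c(OCc3ccccc3)cc2Br)oc2cc(OCc3ccccc3)cc(OCc3ccccc3)c12 | intermediate
7 | 5,7-bis(benzyloxy)-2-[4,5-bis(benzyloxy)-2-(4,4,5,5-tetramethyl-1,3,2-dioxaborolan-2-yl)phenyl]-4H-chromen-4-one | O=c1cc(-c2cc(OCc3ccccc3)c(OCc3ccccc3)cc2B2OC(C)(C)C(C)(C)O2)oc2cc(OCc3ccccc3)cc(OCc3ccccc3)c12 | intermediate
8 | 1-(2,4,6-trihydroxyphenyl)ethanone | CC(=O)c1c(O)cc(O)cc1O | starting material
9 | 1-(benzyloxy)-4-(chloromethyl)benzene | ClCc1ccc(OCc2ccccc2)cc1 | starting material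
10 | 1-{2-hydroxy-4,6-bis[(4-(benzyloxy)benzyl)oxy]phenyl}ethanone | CC(=O)c1c(O)cc(OCc2ccc(OCc3ccccc3)cc2)cc1OCc1ccc(OCc2ccccc2)cc1 | intermediate
11 | 1-{2-hydroxy-3-iodo-4,6-bis[(4-(benzyloxy)benzyl)oxy]phenyl}ethanone | CC(=O)c1c(O)c(I)c(OCc2ccc(OCc3ccccc3)cc2)cc1OCc1ccc(OCc2ccccc2)cc1 | intermediate
12 | 1-{3-iodo-4,6-bis[(4-(benzyloxy)benzyl)oxy]-2-[(4-(trifluoromethyl)benzyl)oxy]phenyl}ethanone | CC(=O)c1c(OCc2ccc(C(F)(F)F)cc2)c(I)c(OCc2ccc(OCc3ccccc3)cc2)cc1OCc1ccc(OCc2ccccc2)cc1 | intermediate
13 | biaryl methyl ketone (tetra-O-benzyl-luteolin joined at C6' to C3 of the protected acetophenone) | CC(=O)c1c(OCc2ccc(C(F)(F)F)cc2)c(-c2cc(OCc3ccccc3)c(OCc3ccccc3)cc2-c2cc(=O)c3c(OCc4ccccc4)cc(OCc4ccccc4)cc3o2)c(OCc2ccc(OCc3ccccc3)cc2)cc1OCc1ccc(OCc2ccccc2)cc1 | intermediate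
14 | trifluoroacetyl ketone of 13 (4,4,4-trifluoro-1-aryl-butane-1,3-dione) | O=C(CC(=O)c1c(OCc2ccc(C(F)(F)F)cc2)c(-c2cc(OCc3ccccc3)c(OCc3ccccc3)cc2-c2cc(=O)c3c(OCc4ccccc4)cc(OCc4ccccc4)cc3o2)c(OCc2ccc(OCc3ccccc3)cc2)cc1OCc1ccc(OCc2ccccc2)cc1)C(F)(F)F | intermediate
15 | diazoketone (2-diazo-1-aryl-ethanone derived from 13) | [N-]=[N+]=CC(=O)c1c(OCc2ccc(C(F)(F)F)cc2)c(-c2cc(OCc3ccccc3)c(OCc3ccccc3)cc2-c2cc(=O)c3c(OCc4ccccc4)cc(OCc4ccccc4)cc3o2)c(OCc2ccc(OCc3ccccc3)cc2)cc1OCc1ccc(OCc2ccccc2)cc1 | intermediate
16 | protected (2R)-flavanone–flavone (4'-O-benzyl, 7-O-[4-(benzyloxy)benzyl], 5-O-[4-(trifluoromethyl)benzyl] on the flavanone; tetra-O-benzyl on the luteolin) | O=C1C[C@H](c2ccc(OCc3ccccc3)cc2)Oc2cc(OCc3ccc(OCc4ccccc4)cc3)c(-c3cc(OCc4ccccc4)c(OCc4ccccc4)cc3-c3cc(=O)c4c(OCc5ccccc5)cc(OCc5ccccc5)cc4o3)c(OCc3ccc(C(F)(F)F)cc3)c21 | intermediate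
17 | 2-{2-[(2R)-5,7-dihydroxy-2-(4-hydroxyphenyl)-4-oxochroman-6-yl]-4,5-dihydroxyphenyl}-5,7-dihydroxy-4H-chromen-4-one | O=C1C[C@H](c2ccc(O)cc2)Oc2cc(O)c(-c3cc(O)c(O)cc3-c3cc(=O)c4c(O)cc(O)cc4o3)c(O)c21 | target

Total step count: 11
Longest linear sequence: 8 steps (steps 1, 2, 3, 4, 8, 9, 10, 11)

Steps most likely to fail

Step 10. The carbenoid may attack the lone pair of an ortho ether oxygen and the resulting oxonium ylide may undergo a 1,2-benzyl shift with ring contraction, or the catalyst may discriminate poorly between the two enantiotopic hydrogens. The fallback sets out from ketone 13 and comes back at 16, closing the same bond by an oxidative instead of a carbenoid route. Ketone 13 is O-acetylated through its potassium enolate (KN(SiMe3)2, THF, −78 °C, then Ac2O) to the enol acetate F1. DDQ with 2,6-dichloropyridine and LiClO4 in 1,2-dichloroethane then abstracts hydride from the benzylic C–H of the 4-(benzyloxy)benzyl ether on the ortho oxygen. The aryloxy-stabilised oxocarbenium ion is trapped by the enol acetate carbon with loss of the acetyl group, giving the racemic protected flavanone F2. Preparative chromatography on a chiral stationary phase (amylose tris(3,5-dimethylphenylcarbamate), supercritical CO2/MeOH) separates 16 from the (S)-enantiomer F3, which is discarded. Competing hydride abstraction at the 7-O ether is the reason this is only a fallback.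

Step 8. Transmetalation at the crowded di-ortho-substituted arylpalladium iodide may be so slow that protodeboronation of 7 and hydrodeiodination of 12 take over. The fallback sets out from iodophenol 11 and comes back at 13, forming the biaryl bond before the ortho oxygen is etherified. Iodophenol 11 is coupled with 7 (Pd(OAc)2, SPhos, K3PO4, toluene/H2O, 90 °C) as its small, unencumbered phenoxide to give the biaryl phenol F4. Alkylation of the chelated hydroxyl with 4-(trifluoromethyl)benzyl bromide (K2CO3, DMF, 60 °C) then gives 13.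

Step 11. Over-reduction may occur while the sluggish electron-poor benzyl ether is still being cleaved: saturation of the flavone C2=C3 bond or hydrogenolytic opening of ring C at C2–O1. The fallback sets out from 16 and comes back at 17 by a non-reductive global debenzylation. BCl3 with pentamethylbenzene as cation scavenger in CH2Cl2 at −78 to −20 °C, then MeOH quench, removes the benzyl and 4-alkoxybenzyl groups as cations trapped by the scavenger. The peri 4-(trifluoromethyl)benzyl ether is cleaved by chelation-assisted chloride attack. The low temperature is meant to keep C2 from ionising. No new isolated compound is passed through (entry F0).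

Further compounds
F1 | step 10 | enol acetate of 13 (1-aryl-vinyl acetate) | C=C(OC(C)=O)c1c(OCc2ccc(C(F)(F)F)cc2)c(-c2cc(OCc3ccccc3)c(OCc3ccccc3)cc2-c2cc(=O)c3c(OCc4ccccc4)cc(OCc4ccccc4)cc3o2)c(OCc2ccc(OCc3ccccc3)cc2)cc1OCc1ccc(OCc2ccccc2)cc1
F2 | step 10 | racemic protected flavanone–flavone (racemate of 16) | O=C1CC(c2ccc(OCc3ccccc3)cc2)Oc2cc(OCc3ccc(OCc4ccccc4)cc3)c(-c3cc(OCc4ccccc4)c(OCc4ccccc4)cc3-c3cc(=O)c4c(OCc5ccccc5)cc(OCc5ccccc5)cc4o3)c(OCc3ccc(C(F)(F)F)cc3)c21
F3 | step 10 | (2S)-enantiomer of 16 | O=C1C[C@@H](c2ccc(OCc3ccccc3)cc2)Oc2cc(OCc3ccc(OCc4ccccc4)cc3)c(-c3cc(OCc4ccccc4)c(OCc4ccccc4)cc3-c3cc(=O)c4c(OCc5ccccc5)cc(OCc5ccccc5)cc4o3)c(OCc3ccc(C(F)(F)F)cc3)c21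
F4 | step 8 | biaryl phenol (13 lacking the 4-(trifluoromethyl)benzyl group) | CC(=O)c1c(O)c(-c2cc(OCc3ccccc3)c(OCc3ccccc3)cc2-c2cc(=O)c3c(OCc4ccccc4)cc(OCc4ccccc4)cc3o2)c(OCc2ccc(OCc3ccccc3)cc2)cc1OCc1ccc(OCc2ccccc2)cc1
F0 | step 11 | none | none
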